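**Plan**

- Retrosynthetic cuts, in order: the two O–Si bonds (protecting groups); the C2–C1′ bond between the quaternary ring carbon and the first side-chain CH2 (fragment union); the pyranone ring at O1–C2 and C2–C3 (back to an o-hydroxyacetophenone and an acetate unit); the aryl–acetyl bond (back to 2-bromo-1,4-dimethoxybenzene).
- Enabling feature: in the pyranone ring, C2 lies β to the C4 ketone and α to ring oxygen O1 and already bears the methyl group. At the chromone oxidation level (C2=C3) it is the flat, prochiral, electrophilic end of the vinylogous ester O1–C2=C3–C4=O. The side chain is a primary alkyl that maps onto the terminal alkene of 2-methylpent-4-en-2-ol.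
- Forward order: arene acylation with ortho-demethylation; closure of the pyranone ring by Claisen condensation/cyclodehydration; methyl-to-silyl exchange on O6; union of chromone and alkene by hydrozirconation/copper-catalysed asymmetric conjugate addition; global desilylation.
- Stereochemistry: the only stereocentre, C2 (R), is created in the fragment union by the chiral copper catalyst (alkyl delivery to the Re face of C2). It is guarded against retro-oxa-Michael scrambling by enolate silylation and a buffered final deprotection.
- Helpers: the C2=C3 unsaturation (consumed in the key step), the transient silyl enol ether, and the TBS/TES ethers (removed in the last step).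

Key step: step 6

Remark: the sense of induction of a copper–phosphoramidite catalyst on a 2-methylchromone cannot be read with certainty from enone precedents; it is assumed that one ligand antipode (both are available) delivers the alkyl group to the Re face of C2, and that antipode is to be identified in a first run.

**Route**

Step 1
Reactants: 1 2-bromo-1,4-dimethoxybenzene
Product: 3 1-(4-bromo-2-hydroxy-5-methoxyphenyl)ethan-1-one, via dimethoxy ketone 2 (not isolated)
Conditions: AcCl (1.2 equiv), AlCl3 (2.5 equiv), CH2Cl2, 0 °C → 40 °C; aq. HCl
Reagents that add atoms: acetyl chloride, CC(=O)Cl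
Why: Friedel–Crafts acylation should go para to bromine and ortho to a methoxy group (the only unhindered, doubly directed position), and excess AlCl3 chelated between the new carbonyl and the ortho-methoxy oxygen should then cleave only that methyl ether (chelation-assisted O-demethylation), leaving the 5-OMe intact.

Step 2
Reactants: 3 1-(4-bromo-2-hydroxy-5-methoxyphenyl)ethan-1-one
Product: 5 7-bromo-6-methoxy-2-methyl-4H-chromen-4-one, via 1,3-diketone 4 (not isolated)
Conditions: NaH (4 equiv), EtOAc (6 equiv), THF, reflux; aq. HCl; crude 4 in AcOH, conc. HCl (cat.), 90 °C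
Reagents that add atoms: ethyl acetate, CCOC(C)=O
Why: Claisen condensation of the phenoxide–enolate dianion with ethyl acetate gives the β-diketone, whose phenol adds to the distal carbonyl and dehydrates under acid to the aromatic 4-pyranone (classical 2-methylchromone synthesis), the aryl bromide and methyl ether being inert.

Step 3
Reactants: 5 7-bromo-6-methoxy-2-methyl-4H-chromen-4-one
Product: 6 7-bromo-6-hydroxy-2-methyl-4H-chromen-4-one
Conditions: BBr3 (3 equiv), CH2Cl2, −78 °C → rt; H2O
Reagents that add atoms: none
Why: BBr3 cleavage of the aryl methyl ether is placed at the chromone stage because the aromatic pyranone tolerates the Lewis acid, whereas the later tertiary alcohol and C2 stereocentre would not.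

Step 4
Reactants: 6 7-bromo-6-hydroxy-2-methyl-4H-chromen-4-one
Product: 7 7-bromo-6-[(tert-butyldimethylsilyl)oxy]-2-methyl-4H-chromen-4-one
Conditions: TBSCl, imidazole, DMF, rt
Reagents that add atoms: tert-butyldimethylsilyl chloride, CC(C)(C)[Si](C)(C)Cl
Why: Imidazole-promoted silylation of the phenol masks the acidic OH, which would otherwise quench the organometallic and deactivate the acceptor as its phenoxide.

Step 5
Reactants: 8 2-methylpent-4-en-2-ol
Product: 9 triethyl[(2-methylpent-4-en-2-yl)oxy]silane
Conditions: TESOTf, 2,6-lutidine, CH2Cl2, 0 °C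
Reagents that add atoms: triethylsilyl trifluoromethanesulfonate, CC[Si](CC)(CC)OS(=O)(=O)C(F)(F)F
Why: Silyl triflate/2,6-lutidine silylation of the hindered tertiary alcohol removes the only proton source of the side-chain fragment before hydrozirconation.

Step 6
Reactants: 9 triethyl[(2-methylpent-4-en-2-yl)oxy]silane, 7 7-bromo-6-[(tert-butyldimethylsilyl)oxy]-2-methyl-4H-chromen-4-one
Product: 12 (R)-7-bromo-6-[(tert-butyldimethylsilyl)oxy]-2-methyl-2-{4-methyl-4-[(triethylsilyl)oxy]pentyl}chroman-4-one, via alkylzirconocene chloride 10 (not isolated), via trimethylsilyl enol ether 11 (not isolated)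
Conditions: 9 (2.5 equiv), Cp2Zr(H)Cl (2.0 equiv), CH2Cl2, rt; then CuCl (10 mol%)/AgNTf2 (11 mol%), BINOL-derived N,N-bis(1-phenylethyl)phosphoramidite L* (11 mol%), TMSCl (3 equiv), 7 (1.0 equiv), Et2O, 0 °C → rt; aq. NH4Cl, then AcOH/THF/H2O, 0 °C
Reagents that add atoms: none
Why: Proposed new method: anti-Markovnikov hydrozirconation of the terminal alkene of 9 gives primary alkylzirconocene 10, which transmetalates to the chiral Cu(I)–phosphoramidite; the alkylcopper binds the C2=C3 bond of the TMSCl-activated chromone, adds oxidatively at C2 and reductively eliminates to forge the C2–CH2 bond, and the enolate is captured as silyl enol ether 11, which is hydrolysed to ketone 12 on work-up. The closest known reaction types are the copper-catalysed asymmetric conjugate addition of alkylzirconocenes to β-methyl cyclic enones (all-carbon quaternary centres) and the copper-catalysed asymmetric addition of alkyl Grignard reagents to 2-unsubstituted chromones; the untested extension is a 2-methylchromone, a less electrophilic vinylogous ester giving an oxygen-bearing quaternary centre, and it is argued from the 4-silyloxybenzopyrylium character that O-silylation at C4 confers on C2. No ring is closed, the step being an intermolecular fragment union. The C2 stereocentre is set by the catalyst alone, which must deliver the alkyl group to the Re face of C2 (O1 > C3 > CH3) of the flat benzopyranone, the discrimination resting on the difference between the planar fused O-aryl flank and the small methyl group, as between ring CH2 and methyl in 3-methylcyclohexenone. The step needs 1,4- over 1,2-addition (soft alkylcopper; no free Zr–H because 9 is in excess), tolerance of the aryl bromide (Cu(I) and alkylzirconium should not insert into Ar–Br at room temperature) and, above all, no E1cB opening of the β-aryloxy enolate, which would racemise C2 through the ring-opened phenoxide enone; in situ O-silylation to 11 secures this.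

Step 7
Reactants: 12 (R)-7-bromo-6-[(tert-butyldimethylsilyl)oxy]-2-methyl-2-{4-methyl-4-[(triethylsilyl)oxy]pentyl}chroman-4-one
Product: 13 (R)-7-bromo-6-hydroxy-2-(4-hydroxy-4-methylpentyl)-2-methylchroman-4-one
Conditions: TBAF (3 equiv), AcOH (3 equiv), THF, 0 °C → rt
Reagents that add atoms: none
Why: Fluoride-mediated desilylation buffered with acetic acid should cleave the aryl TBS and tertiary alkyl TES ethers while the medium stays too weakly basic for enolisation/retro-oxa-Michael opening at C2 and too weakly acidic for dehydration of the tertiary alcohol, so the C2 configuration is retained.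

**Compound list**

1 | 2-bromo-1,4-dimethoxybenzene | COc1ccc(OC)c(Br)c1 | starting material
2 | 1-(4-bromo-2,5-dimethoxyphenyl)ethan-1-one | CC(=O)c1cc(OC)c(Br)cc1OC | intermediate
3 | 1-(4-bromo-2-hydroxy-5-methoxyphenyl)ethan-1-one | CC(=O)c1cc(OC)c(Br)cc1O | intermediate
4 | 1-(4-bromo-2-hydroxy-5-methoxyphenyl)butane-1,3-dione | CC(=O)CC(=O)c1cc(OC)c(Br)cc1O | intermediate
5 | 7-bromo-6-methoxy-2-methyl-4H-chromen-4-one | Cc1cc(=O)c2cc(OC)c(Br)cc2o1 | intermediate
6 | 7-bromo-6-hydroxy-2-methyl-4H-chromen-4-one | Cc1cc(=O)c2cc(O)c(Br)cc2o1 | intermediate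
7 | 7-bromo-6-[(tert-butyldimethylsilyl)oxy]-2-methyl-4H-chromen-4-one | Cc1cc(=O)c2cc(O[Si](C)(C)C(C)(C)C)c(Br)cc2o1 | intermediate
8 | 2-methylpent-4-en-2-ol | C=CCC(C)(C)O | starting material
9 | triethyl[(2-methylpent-4-en-2-yl)oxy]silane | C=CCC(C)(C)O[Si](CC)(CC)CC | intermediate
10 | chlorobis(cyclopentadienyl)[4-methyl-4-(triethylsilyloxy)pentyl]zirconium (Cp rings drawn σ-bonded) | CC[Si](CC)(CC)OC(C)(C)CCC[Zr](Cl)(C1C=CC=C1)C1C=CC=C1 | intermediate
11 | (R)-7-bromo-6-[(tert-butyldimethylsilyl)oxy]-2-methyl-2-{4-methyl-4-[(triethylsilyl)oxy]pentyl}-4-[(trimethylsilyl)oxy]-2H-chromene | CC(C)(O[Si](CC)(CC)CC)CCC[C@]1(C)C=C(O[Si](C)(C)C)c2cc(O[Si](C)(C)C(C)(C)C)c(Br)cc2O1 | intermediate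
12 | (R)-7-bromo-6-[(tert-butyldimethylsilyl)oxy]-2-methyl-2-{4-methyl-4-[(triethylsilyl)oxy]pentyl}chroman-4-one | CC(C)(O[Si](CC)(CC)CC)CCC[C@]1(C)CC(=O)c2cc(O[Si](C)(C)C(C)(C)C)c(Br)cc2O1 | intermediate
13 | (R)-7-bromo-6-hydroxy-2-(4-hydroxy-4-methylpentyl)-2-methylchroman-4-one | CC(C)(O)CCC[C@]1(C)CC(=O)c2cc(O)c(Br)cc2O1 | target

**Step count**

Total steps: 7. Longest linear sequence: 6 steps (1 → 3 → 5 → 6 → 7 → 12 → 13; step 5 prepares the side-chain fragment 9).

**Steps most likely to fail**

1. Step 6 (proposed new method). The alkylcopper may fail to add to the hindered, electron-rich vinylogous ester, so that no turnover occurs, or it may add with poor facial selectivity. The fallback uses known chemistry and builds the ring around a chain that is already in place. It sets out from 3. BBr3 demethylation should give 1-(4-bromo-2,5-dihydroxyphenyl)ethan-1-one F1. Kabbe condensation of this ketone under argon (pyrrolidine, MeOH, heat) with commercial 6-hydroxy-6-methylheptan-2-one (CC(=O)CCCC(C)(C)O) should give rac-7-bromo-6-hydroxy-2-(4-hydroxy-4-methylpentyl)-2-methylchroman-4-one F2. Preparative chromatography on a chiral stationary phase would then separate the target from (S)-7-bromo-6-hydroxy-2-(4-hydroxy-4-methylpentyl)-2-methylchroman-4-one F3, which can be returned to F2 with pyrrolidine through the reversible oxa-Michael step and recycled. The fallback comes back to the route at 13.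

2. Step 7. Base-induced ring opening at C2 during fluoride treatment would erode the enantiomeric purity, and cleavage of the hindered tertiary silyl ether may be incomplete. The fallback replaces the fluoride-labile phenol protection by an acid-labile one, so that no basic step follows the fragment union. It sets out from 6. MOMCl and iPr2NEt should give 7-bromo-6-(methoxymethoxy)-2-methyl-4H-chromen-4-one F4. Conjugate addition of 10 (from 9) under the conditions of step 6 would pass through (R)-7-bromo-6-(methoxymethoxy)-2-methyl-2-{4-methyl-4-[(triethylsilyl)oxy]pentyl}-4-[(trimethylsilyl)oxy]-2H-chromene F5, not isolated, and give (R)-7-bromo-6-(methoxymethoxy)-2-methyl-2-{4-methyl-4-[(triethylsilyl)oxy]pentyl}chroman-4-one F6. Dilute HCl in MeOH at rt should then remove the MOM and TES groups in one acidic operation. The fallback comes back to the route at 13.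

3. Step 2. O-acylation of the phenoxide, self-condensation of the ester or incomplete acylation of the enolate may lower the efficiency of the Claisen stage. The fallback introduces the two carbons with an amide acetal instead of an ester enolate reaction. It sets out from 3. Heating with N,N-dimethylacetamide dimethyl acetal in toluene should give (E)-1-(4-bromo-2-hydroxy-5-methoxyphenyl)-3-(dimethylamino)but-2-en-1-one F7. Warming F7 in AcOH should close the pyranone ring with loss of the amine. The fallback comes back to the route at 5.

**Further compounds**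

F1 | step 6 | 1-(4-bromo-2,5-dihydroxyphenyl)ethan-1-one | CC(=O)c1cc(O)c(Br)cc1O
F2 | step 6 | rac-7-bromo-6-hydroxy-2-(4-hydroxy-4-methylpentyl)-2-methylchroman-4-one | CC(C)(O)CCCC1(C)CC(=O)c2cc(O)c(Br)cc2O1
F3 | step 6 | (S)-7-bromo-6-hydroxy-2-(4-hydroxy-4-methylpentyl)-2-methylchroman-4-one | CC(C)(O)CCC[C@@]1(C)CC(=O)c2cc(O)c(Br)cc2O1
F4 | step 7 | 7-bromo-6-(methoxymethoxy)-2-methyl-4H-chromen-4-one | Cc1cc(=O)c2cc(OCOC)c(Br)cc2o1
F5 | step 7 | (R)-7-bromo-6-(methoxymethoxy)-2-methyl-2-{4-methyl-4-[(triethylsilyl)oxy]pentyl}-4-[(trimethylsilyl)oxy]-2H-chromene | CC(C)(O[Si](CC)(CC)CC)CCC[C@]1(C)C=C(O[Si](C)(C)C)c2cc(OCOC)c(Br)cc2O1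
F6 | step 7 | (R)-7-bromo-6-(methoxymethoxy)-2-methyl-2-{4-methyl-4-[(triethylsilyl)oxy]pentyl}chroman-4-one | CC(C)(O[Si](CC)(CC)CC)CCC[C@]1(C)CC(=O)c2cc(OCOC)c(Br)cc2O1
F7 | step 2 | (E)-1-(4-bromo-2-hydroxy-5-methoxyphenyl)-3-(dimethylamino)but-2-en-1-one | CN(C)/C(C)=C/C(=O)c1cc(OC)c(Br)cc1O
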